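**Plan**

- The target is the 1β-(E)-4-methoxycinnamate of polygodial (drimane numbering: ring A = C1–C5, C10; ring B = C5–C10; C11 on C9, C12 on C8; the C10 methyl defines the β face). Retrosynthesis cuts the ester C–O bond, takes the C11/C12 aldehydes back to a diol and then to the C9 ketone and C8 methyl of a carvone-type enone, and opens ring A at C1–C2 and C3–C4.
- Enabling feature: in ring A the C2–C3 ethano unit lies between the gem-dimethyl carbon C4 (a latent tertiary radical, i.e. an isopropenyl group on C5) and the carbinol carbon C1 (a latent aldehyde on C10). These two carbons are 1,4-related across the C5–C10 bond of ring B, so an acrylate can be stitched in by radical addition followed by aldol closure.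
- Forward: (R)-carvone supplies ring B with C5, the isopropenyl group, the C8 methyl and the C9 carbonyl. C10 is made quaternary (methylation, hydroxymethylation, oxidation) and ring A is then annulated.
- The helper carboxyl at C2 is removed through the C1 ketone, C1 is reset by hydride and esterified. C9=O is methylenated and hydroborated (C11), C12 is oxidised, and a Swern oxidation finishes the route.
- Stereochemistry: C5 comes from (R)-carvone; C10 from enolate attack anti to the isopropenyl group, which fixes the trans ring fusion; C1 from axial hydride delivery anti to the C10 methyl; C9 from hydroboration anti to the C10 methyl.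

Key step: step 4

Remark on the chemistry: (E)-4-methoxycinnamoyl chloride is taken as a commercial reagent; α/β descriptors refer to the usual drimane drawing with the C10 methyl β and H-5 α.

**Step 1**
Reactants: 1 (R)-(–)-carvone
Product: 3 (5R,6S)-2,6-dimethyl-5-(prop-1-en-2-yl)cyclohex-2-en-1-one (trans-6-methylcarvone; the C6 epimer is carried along), via lithium dienolate 2 (not isolated)
Conditions: LiN(i-Pr)2 (1.05 equiv), THF, −78 °C; MeI, −78 to 0 °C
Reagents that add atoms: iodomethane, CI
Why: Kinetic α′-deprotonation gives the cross-conjugated lithium dienolate, which is C-methylated (enolate alkylation); the C6 configuration does not matter because this centre is planarised again in step 2.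

**Step 2**
Reactants: 3 trans-6-methylcarvone
Product: 5 (5S,6R)-6-(hydroxymethyl)-2,6-dimethyl-5-(prop-1-en-2-yl)cyclohex-2-en-1-one (CH2OH trans and methyl cis to isopropenyl), via lithium enolate 4 (not isolated)
Conditions: LiN(i-Pr)2, THF, −78 °C; monomeric CH2O (cracked paraformaldehyde), −78 °C; AcOH quench at −78 °C
Reagents that add atoms: formaldehyde, C=O
Why: Aldol hydroxymethylation of the tetrasubstituted enolate; formaldehyde should enter anti to the adjacent pseudoaxial isopropenyl group, setting the quaternary centre that becomes C10, and the cold acidic quench suppresses retro-aldol.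

**Step 3**
Reactants: 5 hydroxymethyl ketone
Product: 6 (1R,6S)-1,3-dimethyl-2-oxo-6-(prop-1-en-2-yl)cyclohex-3-ene-1-carbaldehyde (CHO trans to isopropenyl)
Conditions: DMP, CH2Cl2, 0 °C to rt
Reagents that add atoms: none
Why: Dess–Martin oxidation of the neopentyl primary alcohol under neutral conditions should give the non-enolisable β-keto aldehyde without retro-Claisen loss of the formyl group.

**Step 4**
Reactants: 6 β-keto aldehyde; 7 tert-butyl acrylate
Product: 10 tert-butyl 1α-hydroxy-9-oxo-11-nordrim-7-ene-2α-carboxylate (trans-fused; expected major diastereomer; C1/C2 isomers converge in steps 5 to 7), via tertiary alkyl radical 8 (not isolated), via ferric ester enolate 9 (not isolated)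
Conditions: Fe(acac)3 (0.3 equiv), PhSiH3 (2.5 equiv), 7 (3 equiv), EtOH/(CH2OH)2, 0 °C to rt
Reagents that add atoms: tert-butyl acrylate (7), C=CC(=O)OC(C)(C)C
Why: An iron hydride formed from Fe(acac)3 and PhSiH3 transfers a hydrogen atom to the CH2 terminus of the isopropenyl group (Mukaiyama-type HAT) to give tertiary radical 8, whose Giese addition to the acrylate forms C3–C4; the α-ester radical is reduced by divalent iron to the enolate 9 (radical–polar crossover), which closes onto the neighbouring aldehyde to form C1–C2. The closest known reaction type is the iron-catalysed HAT-initiated Giese–aldol annulation of a γ,δ-unsaturated aldehyde with an α,β-unsaturated carbonyl compound. Ring A closes by a 6-(enolexo)-exo-trig aldol through a chair in which the C5 and C10 arms are both equatorial on ring B, so the trans fusion follows from the trans relationship set in step 2. Of the new stereocentres, C2 should carry its ester equatorial (avoiding 1,3-diaxial contact with the C4 and C10 methyls) and C1 its hydroxyl axial (chelated Zimmerman–Traxler closure); neither is relied on, since C1 is reset in steps 5 and 7 and C2 loses its substituent in step 6. The step needs chemoselective HAT to the electron-rich 1,1-disubstituted alkene over the electron-poor C7=C8 enone and the acrylate, secured by polarity matching, and aldol closure ahead of enolate protonation, secured by the proximity of the highly electrophilic, non-enolisable aldehyde.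

**Step 5**
Reactants: 10 hydroxy ester
Product: 11 tert-butyl 1,9-dioxo-11-nordrim-7-ene-2-carboxylate (β-keto ester, C2 epimerisable)
Conditions: DMP, CH2Cl2, rt
Reagents that add atoms: none
Why: Dess–Martin oxidation of the secondary carbinol funnels all C1/C2 diastereomers of 10 into one β-keto ester under neutral conditions that avoid retro-aldol.

**Step 6**
Reactants: 11 β-keto ester
Product: 13 11-nordrim-7-ene-1,9-dione (5α-H, 10β-methyl), via β-keto acid 12 (not isolated)
Conditions: TFA, CH2Cl2, rt; then toluene, 80 °C
Reagents that add atoms: none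
Why: Acidolysis of the tert-butyl ester followed by thermal decarboxylation of the β-keto acid removes the helper carboxyl without exposing the non-enolisable 1,9-diketone to nucleophilic base (no retro-Claisen opening).

**Step 7**
Reactants: 13 ene-dione
Product: 14 1β-hydroxy-11-nordrim-7-en-9-one
Conditions: NaBH4, MeOH/CH2Cl2 (1:1), −78 °C
Reagents that add atoms: none
Why: Chemoselective borohydride reduction of the saturated C1 ketone beside the less electrophilic conjugated C9 ketone (as with Wieland–Miescher-type ene-diones); axial hydride delivery from the α face, anti to the axial C10 methyl, should give the equatorial 1β-alcohol.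

**Step 8**
Reactants: 14 1β-alcohol; 15 (E)-4-methoxycinnamoyl chloride
Product: 16 1β-[(E)-4-methoxycinnamoyloxy]-11-nordrim-7-en-9-one
Conditions: Et3N, DMAP (cat.), CH2Cl2, 0 to 40 °C
Reagents that add atoms: (E)-4-methoxycinnamoyl chloride (15), COc1ccc(/C=C/C(Cl)=O)cc1
Why: DMAP-catalysed acylation through the acylpyridinium ion should esterify the hindered equatorial alcohol with retention at C1 (the C–O bond is untouched) and blocks retro-aldol in later steps.

**Step 9**
Reactants: 16 keto ester
Product: 17 1β-[(E)-4-methoxycinnamoyloxy]drima-7,9(11)-diene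
Conditions: Zn dust, CH2Br2, TiCl4, THF/CH2Cl2, 0 °C to rt
Reagents that add atoms: dibromomethane, BrCBr
Why: Takai–Lombardo methylenation, whose non-basic titanium–zinc methylene reagent olefinates hindered ketones 1,2-selectively and leaves esters untouched.

**Step 10**
Reactants: 17 diene
Product: 19 1β-[(E)-4-methoxycinnamoyloxy]drim-7-en-11-ol (9α-H, 9β-CH2OH), via B-alkyl-9-BBN adduct 18 (not isolated)
Conditions: 9-BBN, THF, 0 °C to rt; then H2O2, aq. NaOAc, 0 °C to rt
Reagents that add atoms: 9-BBN, B1C2CCCC1CCC2 (for intermediate 18 only); hydrogen peroxide, OO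
Why: Hydroboration–oxidation; 9-BBN should add only to the terminal exocyclic C9=C11 bond (boron to C11), not to the trisubstituted C7=C8 or the electron-poor cinnamate alkene, from the α face opposite the axial C10 methyl, placing hydrogen at C9α and the CH2OH 9β.

**Step 11**
Reactants: 19 homoallylic alcohol
Product: 20 1β-[(E)-4-methoxycinnamoyloxy]drim-7-ene-11,12-diol
Conditions: SeO2 (0.5 equiv), t-BuOOH, CH2Cl2, rt
Reagents that add atoms: tert-butyl hydroperoxide, CC(C)(C)OO (oxygen relayed by SeO2, O=[Se]=O)
Why: Riley allylic oxidation (ene reaction, then [2,3]-sigmatropic shift) delivers oxygen at the more substituted alkene terminus, on the C8 methyl in preference to the hindered C9 methine, with C7=C8 restored; catalytic SeO2 with t-BuOOH is chosen to stop at the allylic alcohol.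

**Step 12**
Reactants: 20 diol
Product: 21 1β-[(E)-4-methoxycinnamoyloxy]drim-7-ene-11,12-dial (target)
Conditions: (COCl)2, DMSO, CH2Cl2, −78 °C; Et3N, −78 to −30 °C
Reagents that add atoms: none
Why: Swern oxidation converts both primary hydroxyls into alkoxysulfonium ions before base is added, so the 1,4-diol should give the dialdehyde without lactol or lactone formation, and the low temperature protects the epimerisable 9β-formyl centre and the position of the C7=C8 bond.

**Compound list**

1 | (R)-(–)-carvone | CC(=C)[C@@H]1CC=C(C)C(=O)C1 | starting material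
2 | lithium dienolate of 1 | CC(=C)[C@@H]1CC=C(C)C(O[Li])=C1 | intermediate
3 | (5R,6S)-2,6-dimethyl-5-(prop-1-en-2-yl)cyclohex-2-en-1-one (trans-6-methylcarvone, with C6 epimer) | CC(=C)[C@@H]1CC=C(C)C(=O)[C@H]1C | intermediate
4 | lithium enolate of 3 | CC(=C)[C@@H]1CC=C(C)C(O[Li])=C1C | intermediate
5 | (5S,6R)-6-(hydroxymethyl)-2,6-dimethyl-5-(prop-1-en-2-yl)cyclohex-2-en-1-one | CC(=C)[C@@H]1CC=C(C)C(=O)[C@@]1(C)CO | intermediate
6 | (1R,6S)-1,3-dimethyl-2-oxo-6-(prop-1-en-2-yl)cyclohex-3-ene-1-carbaldehyde | CC(=C)[C@@H]1CC=C(C)C(=O)[C@@]1(C)C=O | intermediate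
7 | tert-butyl acrylate | C=CC(=O)OC(C)(C)C | starting material
8 | tertiary alkyl radical from HAT to 6 | C[C](C)[C@@H]1CC=C(C)C(=O)[C@@]1(C)C=O | intermediate
9 | ferric ester enolate of the Giese adduct (drawn as the enolate anion) | CC(C)(CC=C([O-])OC(C)(C)C)[C@@H]1CC=C(C)C(=O)[C@@]1(C)C=O | intermediate
10 | tert-butyl 1α-hydroxy-9-oxo-11-nordrim-7-ene-2α-carboxylate (expected major diastereomer) | O[C@H]1[C@@H](C(=O)OC(C)(C)C)CC(C)(C)[C@@H]2CC=C(C)C(=O)[C@@]12C | intermediate
11 | tert-butyl 1,9-dioxo-11-nordrim-7-ene-2-carboxylate | O=C1[C@@H](C(=O)OC(C)(C)C)CC(C)(C)[C@@H]2CC=C(C)C(=O)[C@@]12C | intermediate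
12 | 1,9-dioxo-11-nordrim-7-ene-2-carboxylic acid | O=C1[C@@H](C(=O)O)CC(C)(C)[C@@H]2CC=C(C)C(=O)[C@@]12C | intermediate
13 | 11-nordrim-7-ene-1,9-dione | O=C1CCC(C)(C)[C@@H]2CC=C(C)C(=O)[C@@]12C | intermediate
14 | 1β-hydroxy-11-nordrim-7-en-9-one | O[C@@H]1CCC(C)(C)[C@@H]2CC=C(C)C(=O)[C@@]12C | intermediate
15 | (E)-4-methoxycinnamoyl chloride | COc1ccc(/C=C/C(Cl)=O)cc1 | starting material
16 | 1β-[(E)-4-methoxycinnamoyloxy]-11-nordrim-7-en-9-one | COc1ccc(/C=C/C(=O)O[C@@H]2CCC(C)(C)[C@@H]3CC=C(C)C(=O)[C@@]23C)cc1 | intermediate
17 | 1β-[(E)-4-methoxycinnamoyloxy]drima-7,9(11)-diene | COc1ccc(/C=C/C(=O)O[C@@H]2CCC(C)(C)[C@@H]3CC=C(C)C(=C)[C@@]23C)cc1 | intermediate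
18 | 9-[1β-((E)-4-methoxycinnamoyloxy)drim-7-en-11-yl]-9-borabicyclo[3.3.1]nonane | COc1ccc(/C=C/C(=O)O[C@@H]2CCC(C)(C)[C@@H]3CC=C(C)[C@H](CB4C5CCCC4CCC5)[C@@]23C)cc1 | intermediate
19 | 1β-[(E)-4-methoxycinnamoyloxy]drim-7-en-11-ol | COc1ccc(/C=C/C(=O)O[C@@H]2CCC(C)(C)[C@@H]3CC=C(C)[C@H](CO)[C@@]23C)cc1 | intermediate
20 | 1β-[(E)-4-methoxycinnamoyloxy]drim-7-ene-11,12-diol | COc1ccc(/C=C/C(=O)O[C@@H]2CCC(C)(C)[C@@H]3CC=C(CO)[C@H](CO)[C@@]23C)cc1 | intermediate
21 | 1β-[(E)-4-methoxycinnamoyloxy]drim-7-ene-11,12-dial | COc1ccc(/C=C/C(=O)O[C@@H]2CCC(C)(C)[C@@H]3CC=C(C=O)[C@H](C=O)[C@@]23C)cc1 | target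

**Step count and risks**

Total steps: 12. Longest linear sequence: 12 steps (1 to 21).

Steps most likely to fail:

1. Step 4. The β-keto aldehyde may lose its formyl group by retro-Claisen cleavage in the protic reducing medium, the aldehyde may be reduced, or the ester enolate may be protonated before ring closure. The fallback sets out from alcohol 5 and returns at 10, forming the two bonds in separate operations. Giese coupling of 5 with 7 under the same iron hydride conditions (no aldehyde present) should give tert-butyl 4-[2-(hydroxymethyl)-2,4-dimethyl-3-oxocyclohex-4-en-1-yl]-4-methylpentanoate F1. DMP oxidation would give the corresponding 2-formyl compound, tert-butyl 4-(2-formyl-2,4-dimethyl-3-oxocyclohex-4-en-1-yl)-4-methylpentanoate F2. Ester-enolate formation with LiN(i-Pr)2 in THF at −78 °C would then close ring A by intramolecular aldol to 10.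

2. Step 9. Methylene transfer to the C9 carbonyl may be blocked by steric shielding from the quaternary C10, the C8 methyl and the peri C1 ester. The fallback sets out from 14 and returns at 17, delivering C11 intramolecularly from the 1β-oxygen through a temporary silicon tether. Silylation with (bromomethyl)chlorodimethylsilane and imidazole should give the (bromomethyl)dimethylsilyl ether of 14, F3. SmI2 in THF (Barbier cyclisation) would form the six-membered siloxane carbinol F4 with the new CH2 on C9β. Peterson elimination (KH, THF) followed by Bu4NF would release 1β-hydroxydrima-7,9(11)-diene F5, which is acylated with 15 (Et3N, DMAP) to give 17.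

3. Step 11. The ene reaction may occur at the C9 methine instead of the C12 methyl, or C12 may be over-oxidised to the aldehyde, which would cyclise onto the free C11 hydroxyl and be carried on to the lactone. The fallback sets out from 19 and returns at 20, replacing direct C–H oxidation by epoxide chemistry. mCPBA should epoxidise only the electron-rich C7=C8 bond from the α face to give the 7α,8α-epoxide of 19, F6. Cp2TiCl (trivalent titanium, from Cp2TiCl2 and Mn dust) would open it at C8 and, after hydrogen loss from the methyl group, give the 7α-hydroxy-8(12)-ene diol F7. Catalytic O3ReOSiPh3 would then effect 1,3-transposition of the allylic alcohol to the primary C12 alcohol with the trisubstituted C7=C8 bond, i.e. 20.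

**Further compounds**

F1 | step 4 | tert-butyl 4-[2-(hydroxymethyl)-2,4-dimethyl-3-oxocyclohex-4-en-1-yl]-4-methylpentanoate (side chain trans to CH2OH) | CC(C)(CCC(=O)OC(C)(C)C)[C@@H]1CC=C(C)C(=O)[C@@]1(C)CO
F2 | step 4 | tert-butyl 4-(2-formyl-2,4-dimethyl-3-oxocyclohex-4-en-1-yl)-4-methylpentanoate (side chain trans to CHO) | CC(C)(CCC(=O)OC(C)(C)C)[C@@H]1CC=C(C)C(=O)[C@@]1(C)C=O
F3 | step 9 | 1β-[(bromomethyl)dimethylsilyloxy]-11-nordrim-7-en-9-one | BrC[Si](C)(C)O[C@@H]1CCC(C)(C)[C@@H]2CC=C(C)C(=O)[C@@]12C
F4 | step 9 | cyclic 1β-O,11-dimethylsilylene derivative of drim-7-ene-1β,9α-diol (six-membered siloxane, 9α-OH) | O1[C@@H]2CCC(C)(C)[C@@H]3CC=C(C)[C@](O)(C[Si]1(C)C)[C@@]23C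
F5 | step 9 | drima-7,9(11)-dien-1β-ol | O[C@@H]1CCC(C)(C)[C@@H]2CC=C(C)C(=C)[C@@]12C
F6 | step 11 | 7α,8α-epoxy-1β-[(E)-4-methoxycinnamoyloxy]driman-11-ol | COc1ccc(/C=C/C(=O)O[C@@H]2CCC(C)(C)[C@@H]3C[C@H]4O[C@@]4(C)[C@H](CO)[C@@]23C)cc1
F7 | step 11 | 1β-[(E)-4-methoxycinnamoyloxy]drim-8(12)-ene-7α,11-diol | COc1ccc(/C=C/C(=O)O[C@@H]2CCC(C)(C)[C@@H]3C[C@@H](O)C(=C)[C@H](CO)[C@@]23C)cc1
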